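**Retrosynthetic overview**
1. One C16 building block, hexadecane-1,16-diol (1), is used twice; it is desymmetrised to 16-bromohexadecan-1-ol (2).
2. The C16–C17 bond is the only C–C bond made: symmetric dotriacontane-1,32-diol (3) comes from two molecules of 2 by reductive homocoupling.
3. The key disconnection is the ring O1–C2 bond: 3 is closed dehydrogenatively, through hydroxy aldehyde 4 and macrocyclic lactol 5, to the 33-membered lactone 6 (target).
4. Ring order: the single ring is formed last, in the C–O bond-forming step.

Assumption: the SMILES is read as the 33-membered ω-lactone with one ester group and 31 ring CH2 groups (C32H62O2); it is achiral, so the "single enantiomer" is the compound itself and no stereocontrol is needed.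

**Route**

Step 1
Reactants: 1 hexadecane-1,16-diol
Product: 2 16-bromohexadecan-1-ol
Conditions: 48% aq. HBr (1.2 equiv), toluene, reflux, 36 h
Reagents that add atoms: hydrogen bromide, SMILES: Br
Why: Acid-promoted SN2 substitution of one primary hydroxyl by bromide (two-phase monobromination of an α,ω-diol); the bromo alcohol stays in toluene away from the aqueous acid, so the second substitution is slow, and no stereocentre is involved.

Step 2
Reactants: 2 16-bromohexadecan-1-ol (two molecules)
Product: 3 dotriacontane-1,32-diol
Conditions: NiCl2(dme) (5 mol%), 4,4',4''-tri-tert-butyl-2,2':6',2''-terpyridine (5 mol%), Mn powder (1.0 equiv), DMF, 60 °C, 16 h; 1 M HCl quench, recrystallise from hot toluene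
Reagents that add atoms: none
Why: Nickel-catalysed reductive homocoupling (Wurtz-type dimerisation): zerovalent nickel–terpyridine, regenerated by manganese metal, turns the primary alkyl bromide into alkyl radical/alkylnickel species that join C16 to C16, and the neutral medium tolerates the free hydroxyl; no stereocentre is formed.

Step 3
Reactants: 3 dotriacontane-1,32-diol
Product: 6 oxacyclotritriacontan-2-one (target), via 32-hydroxydotriacontanal 4 (not isolated), via oxacyclotritriacontan-2-ol 5 (not isolated)
Conditions: RuH(CO)[C5H3N(CHPtBu2)(CH2NEt2)] (dearomatised PNN pincer hydride, 5 mol%), dry degassed toluene, reflux, argon sweep, 3 fed slowly from a Soxhlet thimble (steady state ≤1 mM, final 2 mM), 48 h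
Reagents that add atoms: none
Why: Proposed new method: acceptorless dehydrogenative macrolactonisation of a long-chain α,ω-diol. The divalent ruthenium pincer hydride reversibly dehydrogenates one CH2OH to aldehyde 4 (uphill, so 4 stays at trace level). The distal hydroxyl then adds to the aldehyde carbon and closes the strain-free 33-membered lactol 5; this is the ring-forming C–O bond. The effective molarity of such large rings (about 0.01–0.05 M) exceeds the ≤4 mM hydroxyl concentration, so ring closure should beat chain growth. Lactol 5 is then dehydrogenated irreversibly to lactone 6 while H2 is swept out. The closest known reaction type is pincer-ruthenium acceptorless dehydrogenative coupling of primary alcohols to esters and of 1,4- to 1,6-diols to five- to seven-membered lactones; long diols are so far known to give only polyesters at high concentration. No stereocentre exists in the target.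

**Compound list**
1 | hexadecane-1,16-diol | OCCCCCCCCCCCCCCCCO | starting material
2 | 16-bromohexadecan-1-ol | OCCCCCCCCCCCCCCCCBr | intermediate
3 | dotriacontane-1,32-diol | OCCCCCCCCCCCCCCCCCCCCCCCCCCCCCCCCO | intermediate
4 | 32-hydroxydotriacontanal (formed in the flask) | O=CCCCCCCCCCCCCCCCCCCCCCCCCCCCCCCCO | intermediate
5 | oxacyclotritriacontan-2-ol (macrocyclic lactol, racemic, formed in the flask) | OC1CCCCCCCCCCCCCCCCCCCCCCCCCCCCCCCO1 | intermediate
6 | oxacyclotritriacontan-2-one (dotriacontan-32-olide, achiral) | O=C1CCCCCCCCCCCCCCCCCCCCCCCCCCCCCCCO1 | target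

**Totals**
Total step count: 3. Longest linear sequence: 3 steps.

**Steps most likely to fail, with fallbacks**

Step 3 (the new ring closure; risks are oligoester formation and slow turnover at high dilution). The fallback uses known chemistry, sets out from 3 and comes back at 6. Diol 3 is monobrominated as in step 1 (48% aq. HBr, toluene, reflux) to 32-bromodotriacontan-1-ol F5. Oxidation with TEMPO (cat.) and PhI(OAc)2 in CH2Cl2–MeCN–H2O at 40 °C gives 32-bromodotriacontanoic acid F6. Slow addition of F6 to Cs2CO3 in DMF at 80 °C (final ≤5 mM) forms cesium 32-bromodotriacontanoate F7, which closes by intramolecular SN2 displacement of bromide by the carboxylate (cesium carboxylate macrolactonisation of an ω-halo acid) to 6.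

Step 2 (risks are hydrodehalogenation, β-hydride elimination, and the waxy product precipitating with the catalyst). The fallback sets out from 2 and comes back at 3. Compound 2 is protected with 3,4-dihydro-2H-pyran (PPTS cat., CH2Cl2) as 2-[(16-bromohexadecyl)oxy]oxane F2. About half of F2 is converted with Mg turnings in THF into [16-(oxan-2-yloxy)hexadecyl]magnesium bromide F3. F3 is coupled with the remaining F2 under Li2CuCl4 catalysis (THF, −10 °C to rt, copper-catalysed alkyl–alkyl Grignard coupling) to 1,32-bis(oxan-2-yloxy)dotriacontane F4. p-TsOH (cat.) in MeOH–THF at 50 °C removes both acetals and returns 3.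

Step 1 (risk is dibromide and unreacted diol that are hard to separate on scale). The fallback sets out from 1 and comes back at 2. Diol 1 in excess (2.5 equiv) is treated with TsCl (1 equiv) and powdered KOH in THF at 0 °C to give 16-hydroxyhexadecyl 4-methylbenzenesulfonate F1; the excess 1 is recovered by crystallisation. LiBr in refluxing acetone then displaces the sulfonate and gives 2.

**Further compounds**
F1 | step 1 | 16-hydroxyhexadecyl 4-methylbenzenesulfonate | Cc1ccc(cc1)S(=O)(=O)OCCCCCCCCCCCCCCCCO
F2 | step 2 | 2-[(16-bromohexadecyl)oxy]oxane (racemic) | BrCCCCCCCCCCCCCCCCOC1CCCCO1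
F3 | step 2 | [16-(oxan-2-yloxy)hexadecyl]magnesium bromide (racemic) | Br[Mg]CCCCCCCCCCCCCCCCOC1CCCCO1
F4 | step 2 | 1,32-bis(oxan-2-yloxy)dotriacontane (mixture of diastereomers) | O1CCCCC1OCCCCCCCCCCCCCCCCCCCCCCCCCCCCCCCCOC1CCCCO1
F5 | step 3 | 32-bromodotriacontan-1-ol | OCCCCCCCCCCCCCCCCCCCCCCCCCCCCCCCCBr
F6 | step 3 | 32-bromodotriacontanoic acid | OC(=O)CCCCCCCCCCCCCCCCCCCCCCCCCCCCCCCBr
F7 | step 3 | cesium 32-bromodotriacontanoate | [Cs+].[O-]C(=O)CCCCCCCCCCCCCCCCCCCCCCCCCCCCCCCBr
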